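**Retrosynthetic overview**
- The target is unmasked last, by hydrogenolysis of its 5,7-di-O-benzyl ether.
- Ring B carries 3'-OH beside 4'-OMe and 5'-OMe, with C2' and C6' unsubstituted. This pattern equals the five ring atoms of 3,4-dimethoxyfuran (O becomes the 3'-oxygen, C2/C5 become C3'/C6', C3/C4 with their methoxy groups become C4'/C5') plus the two carbons of a chromone-bound alkyne (C1', C2'). A Diels–Alder addition forms C1'–C6' and C2'–C3', and acid opening of the oxygen bridge gives the phenol.
- The ethynyl group on C2 of ring C comes from the aldehyde, which comes from the alcohol, which comes from the chromone-2-carboxylate.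
- Ring C comes from a 2-hydroxyacetophenone and diethyl oxalate; ring A comes from 2,4,6-trihydroxyacetophenone by double C-methylation and double O-benzylation.
- Order of rings: A (purchased), C (step 3), B (step 7).

Key step: step 7

Assumption: 3,4-dimethoxyfuran is taken as a purchasable reagent and is used freshly distilled, because this electron-rich furan is sensitive to acid and air.

**Step 1**
Reactants: 1 2,4,6-trihydroxyacetophenone
Product: 2 1-(2,4,6-trihydroxy-3,5-dimethylphenyl)ethanone
Conditions: MeI (2.1 equiv), NaOMe (2.1 equiv), MeOH, 0 °C to rt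
Reagents that add atoms: iodomethane, CI
Why: The phloroglucinol-type phenoxide is alkylated on carbon at the two free ring positions, each flanked by two oxygens, in protic methanol; this known double C-methylation of an acylphloroglucinol installs the future C6 and C8 methyl groups.

**Step 2**
Reactants: 2 1-(2,4,6-trihydroxy-3,5-dimethylphenyl)ethanone
Product: 3 1-[4,6-bis(benzyloxy)-2-hydroxy-3,5-dimethylphenyl]ethanone
Conditions: BnBr (2.1 equiv), K2CO3, DMF, rt
Reagents that add atoms: benzyl bromide, BrCc1ccccc1
Why: Williamson etherification benzylates the 4-OH and one of the two equivalent ortho OH groups, while the remaining ortho OH is held in a hydrogen bond to the acetyl carbonyl and should stay free at this stoichiometry.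

**Step 3**
Reactants: 3 1-[4,6-bis(benzyloxy)-2-hydroxy-3,5-dimethylphenyl]ethanone; 4 diethyl oxalate
Product: 6 ethyl 5,7-bis(benzyloxy)-6,8-dimethyl-4-oxo-4H-chromene-2-carboxylate, via diketo ester 5 (not isolated)
Conditions: NaOEt (3 equiv), EtOH–THF, 60 °C; then HCl in EtOH, 50 °C
Reagents that add atoms: none
Why: Crossed Claisen condensation of the methyl ketone enolate with the non-enolizable oxalate gives the 2,4-dioxo ester, and acid-catalysed attack of the phenol on the C2 ketone with loss of water closes pyranone ring C (classical chromone-2-carboxylate synthesis); the mild acid should leave the 5-benzyl ether in place.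

**Step 4**
Reactants: 6 ethyl 5,7-bis(benzyloxy)-6,8-dimethyl-4-oxo-4H-chromene-2-carboxylate
Product: 7 5,7-bis(benzyloxy)-2-(hydroxymethyl)-6,8-dimethyl-4H-chromen-4-one
Conditions: NaBH4, MeOH–THF, 0 °C
Reagents that add atoms: none
Why: Chemoselective borohydride reduction of the activated C2 ester, which sits on an electron-poor oxygen-bearing sp2 carbon, while the C4 carbonyl is a vinylogous ester further deactivated by the 5,7-dialkoxy ring and should not be reduced at 0 °C.

**Step 5**
Reactants: 7 5,7-bis(benzyloxy)-2-(hydroxymethyl)-6,8-dimethyl-4H-chromen-4-one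
Product: 8 5,7-bis(benzyloxy)-6,8-dimethyl-4-oxo-4H-chromene-2-carbaldehyde
Conditions: Dess–Martin periodinane, CH2Cl2, rt
Reagents that add atoms: none
Why: Dess–Martin oxidation of the primary allylic-type alcohol stops at the aldehyde under neutral, anhydrous conditions that tolerate the benzyl ethers and the pyranone; the electrophilic aldehyde is taken on without storage.

**Step 6**
Reactants: 8 5,7-bis(benzyloxy)-6,8-dimethyl-4-oxo-4H-chromene-2-carbaldehyde
Product: 9 5,7-bis(benzyloxy)-2-ethynyl-6,8-dimethyl-4H-chromen-4-one
Conditions: (MeO)2P(O)CHN2, KOtBu, THF, −78 °C to rt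
Reagents that add atoms: dimethyl (diazomethyl)phosphonate, COP(=O)(OC)C=[N+]=[N-]
Why: Seyferth–Gilbert homologation: the diazophosphonate anion adds to the non-enolizable aldehyde, loss of dimethyl phosphate gives a diazoalkene, and loss of N2 with a 1,2-hydrogen shift of the alkylidene carbene gives the terminal alkyne; the low temperature and the absence of a protic nucleophile protect the pyranone ring.

**Step 7**
Reactants: 9 5,7-bis(benzyloxy)-2-ethynyl-6,8-dimethyl-4H-chromen-4-one; 10 3,4-dimethoxyfuran
Product: 12 5,7-bis(benzyloxy)-2-(3-hydroxy-4,5-dimethoxyphenyl)-6,8-dimethyl-4H-chromen-4-one, via oxanorbornadiene cycloadduct 11 (not isolated)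
Conditions: 10 (4 equiv), ZnI2 (0.2 equiv), ClCH2CH2Cl, 50 °C; then CF3CO2H (2 equiv), 0 °C to rt
Reagents that add atoms: none
Why: Proposed new method: the electron-rich diene 10 should add across the alkyne of 9, whose LUMO is lowered by conjugation with the pyranone C2=C3–C4=O unit and further by ZnI2 on the C4 carbonyl, in a concerted suprafacial [4+2] cycloaddition that closes ring B intermolecularly through the bonds C1'–C6' and C2'–C3' and gives the 7-oxanorbornadiene 11. The closest known reaction type is the Diels–Alder addition of furans to acetylenic esters and ketones followed by acid isomerization of the oxa-bridged adducts to phenols; it has not been shown with a chromon-2-yl alkyne as the dienophile. Acid then ionizes one bridgehead C–O bond to a hydroxycyclohexadienyl cation and loss of the carbinol proton gives the phenol, which takes the adduct out of the retro-Diels–Alder equilibrium. The selectivity needed is opening at the bridgehead next to the chromonyl-bearing carbon (future C6'), so that the oxygen stays on future C3': this mode spreads the charge over C6', C2' and C4' (the last one methoxy-substituted) with the chromonyl group at a nodal carbon, whereas the other mode would put charge on C1', which carries the electron-poor and under acid O-protonated chromonyl group. Because 10 is symmetric the cycloaddition has no regiochemical issue, and the two bridgehead stereocentres of racemic 11 vanish on aromatization, so no stereocontrol is required.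

**Step 8**
Reactants: 12 5,7-bis(benzyloxy)-2-(3-hydroxy-4,5-dimethoxyphenyl)-6,8-dimethyl-4H-chromen-4-one
Product: 13 5,7,3'-trihydroxy-4',5'-dimethoxy-6,8-dimethylflavone
Conditions: H2 (1 atm), Pd/C, EtOAc–MeOH, rt
Reagents that add atoms: none
Why: Catalytic hydrogenolysis cleaves both benzyl aryl ethers, while the flavone C2=C3 bond, part of the conjugated pyranone, should not be reduced at 1 atm and rt; the target has no stereocentre.

**Compound list**
1 | 2,4,6-trihydroxyacetophenone | CC(=O)c1c(O)cc(O)cc1O | starting material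
2 | 1-(2,4,6-trihydroxy-3,5-dimethylphenyl)ethanone | CC(=O)c1c(O)c(C)c(O)c(C)c1O | intermediate
3 | 1-[4,6-bis(benzyloxy)-2-hydroxy-3,5-dimethylphenyl]ethanone | CC(=O)c1c(O)c(C)c(OCc2ccccc2)c(C)c1OCc1ccccc1 | intermediate
4 | diethyl oxalate | CCOC(=O)C(=O)OCC | starting material
5 | ethyl 4-[4,6-bis(benzyloxy)-2-hydroxy-3,5-dimethylphenyl]-2,4-dioxobutanoate (formed as its sodium enolate, not isolated) | CCOC(=O)C(=O)CC(=O)c1c(O)c(C)c(OCc2ccccc2)c(C)c1OCc1ccccc1 | intermediate
6 | ethyl 5,7-bis(benzyloxy)-6,8-dimethyl-4-oxo-4H-chromene-2-carboxylate | CCOC(=O)c1cc(=O)c2c(OCc3ccccc3)c(C)c(OCc3ccccc3)c(C)c2o1 | intermediate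
7 | 5,7-bis(benzyloxy)-2-(hydroxymethyl)-6,8-dimethyl-4H-chromen-4-one | OCc1cc(=O)c2c(OCc3ccccc3)c(C)c(OCc3ccccc3)c(C)c2o1 | intermediate
8 | 5,7-bis(benzyloxy)-6,8-dimethyl-4-oxo-4H-chromene-2-carbaldehyde | O=Cc1cc(=O)c2c(OCc3ccccc3)c(C)c(OCc3ccccc3)c(C)c2o1 | intermediate
9 | 5,7-bis(benzyloxy)-2-ethynyl-6,8-dimethyl-4H-chromen-4-one | C#Cc1cc(=O)c2c(OCc3ccccc3)c(C)c(OCc3ccccc3)c(C)c2o1 | intermediate
10 | 3,4-dimethoxyfuran | COc1cocc1OC | starting material
11 | rac-5,7-bis(benzyloxy)-2-[(1R,4S)-5,6-dimethoxy-7-oxabicyclo[2.2.1]hepta-2,5-dien-2-yl]-6,8-dimethyl-4H-chromen-4-one (racemate, one enantiomer written, not isolated) | COC1=C(OC)[C@@H]2O[C@H]1C=C2c1cc(=O)c2c(OCc3ccccc3)c(C)c(OCc3ccccc3)c(C)c2o1 | intermediate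
12 | 5,7-bis(benzyloxy)-2-(3-hydroxy-4,5-dimethoxyphenyl)-6,8-dimethyl-4H-chromen-4-one | COc1cc(-c2cc(=O)c3c(OCc4ccccc4)c(C)c(OCc4ccccc4)c(C)c3o2)cc(O)c1OC | intermediate
13 | 5,7,3'-trihydroxy-4',5'-dimethoxy-6,8-dimethylflavone | COc1cc(-c2cc(=O)c3c(O)c(C)c(O)c(C)c3o2)cc(O)c1OC | target

**Step count and risks**
Total step count: 8. Longest linear sequence: 8 steps (1 to 13).

Steps most likely to fail:

1. Step 7. Several processes could defeat it:
   - the cycloaddition may be too slow to compete with retro-addition or with acid-induced decomposition of the furan;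
   - the furan may add to the activated alkyne in a conjugate, open-chain fashion instead of [4+2];
   - the bis-enol ether of the adduct may be hydrolysed;
   - the bridge may open toward the wrong bridgehead and give the 2'-phenol.

   Fallback (known chemistry, sets out from 3 and returns at 13): ring B is brought in as a preformed arene. Commercial 3-hydroxy-4,5-dimethoxybenzaldehyde (COc1cc(C=O)cc(O)c1OC) is benzylated (BnBr, K2CO3, DMF) to 3-(benzyloxy)-4,5-dimethoxybenzaldehyde F1. Claisen–Schmidt condensation of 3 with F1 (KOH, EtOH, rt) should give (E)-1-[4,6-bis(benzyloxy)-2-hydroxy-3,5-dimethylphenyl]-3-[3-(benzyloxy)-4,5-dimethoxyphenyl]prop-2-en-1-one F2. Oxidative cyclization with catalytic I2 in DMSO at 120 °C closes ring C to 5,7-bis(benzyloxy)-2-[3-(benzyloxy)-4,5-dimethoxyphenyl]-6,8-dimethyl-4H-chromen-4-one F3. Hydrogenolysis (H2, Pd/C) of all three benzyl ethers gives 13.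

2. Step 6. The basic medium may open the pyranone ring at C2, or a nucleophile may add to the conjugated alkyne as it forms; hydration of the aldehyde may also consume the reagent.

   Fallback (sets out from 8 and returns at 9): olefination followed by elimination instead of carbene rearrangement. Wittig reaction of 8 with Ph3P=CHBr, preformed from (bromomethyl)triphenylphosphonium bromide and NaN(SiMe3)2 in THF at −78 °C, should give (Z)-5,7-bis(benzyloxy)-2-(2-bromoethenyl)-6,8-dimethyl-4H-chromen-4-one F4. Anti elimination of HBr with the non-nucleophilic base DBU (THF, rt to 50 °C) gives 9.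

3. Step 1. Alkylation may run on to dearomatized gem-dimethyl cyclohexadienones, stop at the mono-methyl stage, or occur on oxygen.

   Fallback (sets out from 1 and returns at 2): the methyl groups are introduced as aminomethyl groups. Double Mannich reaction of 1 with formaldehyde and morpholine (EtOH, rt) should give 1-[2,4,6-trihydroxy-3,5-bis(morpholin-4-ylmethyl)phenyl]ethanone F5. Hydrogenolysis of the two benzylic C–N bonds (H2, Pd/C, AcOH, 50 °C) gives 2.

**Further compounds**
F1 | step 7 | 3-(benzyloxy)-4,5-dimethoxybenzaldehyde | COc1cc(C=O)cc(OCc2ccccc2)c1OC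
F2 | step 7 | (E)-1-[4,6-bis(benzyloxy)-2-hydroxy-3,5-dimethylphenyl]-3-[3-(benzyloxy)-4,5-dimethoxyphenyl]prop-2-en-1-one | COc1cc(/C=C/C(=O)c2c(O)c(C)c(OCc3ccccc3)c(C)c2OCc2ccccc2)cc(OCc2ccccc2)c1OC
F3 | step 7 | 5,7-bis(benzyloxy)-2-[3-(benzyloxy)-4,5-dimethoxyphenyl]-6,8-dimethyl-4H-chromen-4-one | COc1cc(-c2cc(=O)c3c(OCc4ccccc4)c(C)c(OCc4ccccc4)c(C)c3o2)cc(OCc2ccccc2)c1OC
F4 | step 6 | (Z)-5,7-bis(benzyloxy)-2-(2-bromoethenyl)-6,8-dimethyl-4H-chromen-4-one | Br/C=C\c1cc(=O)c2c(OCc3ccccc3)c(C)c(OCc3ccccc3)c(C)c2o1
F5 | step 1 | 1-[2,4,6-trihydroxy-3,5-bis(morpholin-4-ylmethyl)phenyl]ethanone | CC(=O)c1c(O)c(CN2CCOCC2)c(O)c(CN2CCOCC2)c1O
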